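**Strategy.** The route cuts the cyclopenta[c]pyran at C5–C6, the only bond of the cyclopentane ring (ring C) that joins two unsubstituted methylene carbons, so both atoms can enter as alkene termini. The key step is a ring-closing metathesis of an acyclic 1,6-diene ester with one vinyl and one propenyl terminus, run in tandem with hydrogenation by the same ruthenium charge. It closes ring C around the C7 methyl centre, which a chirality-transferring Johnson–Claisen rearrangement installs. Elimination then unveils a C4a=C7a enal, a Michael/lactolisation domino with 6-methylheptane-3,4-dione builds the acyl-dihydropyran (ring B), and oxocarbenium C-arylation with 4-hydroxy-5-methylcoumarin plus carbonyl O-methylation complete the chromone (ring A).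

Key step: step 4

Remark: locants C1 to C7a are those of the cyclopenta[c]pyran unit of the target; the two centres made in step 3 and the anomeric centre of lactol 17 are carried as mixtures because later steps erase or ionise them.

Step 1
Reactants: 1 (E)-pent-3-en-2-one
Product: 2 (2R,3E)-pent-3-en-2-ol
Conditions: trans-RuCl2[(S)-xylbinap][(S)-daipen] (0.1 mol %), K2CO3 (2 mol %), i-PrOH, H2 (8 bar), 25 °C
Reagents that add atoms: none
Why: Carbonyl-selective Noyori asymmetric hydrogenation: the ruthenium hydride/diamine NH pair reduces C=O and leaves the C=C bond alone, and the (S)-diphosphine/(S)-diamine catalyst should give the (R)-carbinol, the sense it shows with aryl and alkenyl methyl ketones.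

Step 2
Reactants: 2 (2R,3E)-pent-3-en-2-ol
Product: 4 ethyl (3R,4E)-3-methylhex-4-enoate, via ketene acetal 3 (not isolated)
Conditions: MeC(OEt)3 (6 equiv), EtCO2H (5 mol %), 140 °C, EtOH distilled off
Reagents that add atoms: triethyl orthoacetate CC(OCC)(OCC)OCC
Why: Johnson–Claisen rearrangement: ketene acetal 3 reorganises through a chair transition state with the carbinol methyl group equatorial, so the (R)-carbinol centre is traded suprafacially for the (R)-configured C3 centre (the future C7) and an (E)-propenyl group.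

Step 3
Reactants: 4 ethyl (3R,4E)-3-methylhex-4-enoate
Product: 6 ethyl 3-acetoxy-2-[(2S,3E)-pent-3-en-2-yl]pent-4-enoate (diastereomer mixture at C2 and C3), via lithium aldolate 5 (not isolated)
Conditions: LiN(i-Pr)2 (1.1 equiv), THF, −78 °C; acrolein (1.2 equiv); then Ac2O (1.5 equiv), −78 to 0 °C
Reagents that add atoms: acrolein C=CC=O; acetic anhydride CC(=O)OC(C)=O
Why: Aldol addition of the lithium ester enolate to the carbonyl carbon of acrolein and in situ O-acetylation of aldolate 5; the two new centres (future C7a and C4a) are formed without control because both become sp2 in step 5.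

Step 4
Reactants: 6 ethyl 3-acetoxy-2-[(2S,3E)-pent-3-en-2-yl]pent-4-enoate
Product: 8 ethyl (5S)-2-acetoxy-5-methylcyclopentane-1-carboxylate (diastereomer mixture at C1 and C2), via cyclopentene 7 (not isolated)
Conditions: second-generation Grubbs catalyst RuCl2(=CHPh)(H2IMes)(PCy3) (3 mol %), ClCH2CH2Cl (0.01 M), 45 °C; then H2 (7 bar), 70 °C
Reagents that add atoms: none
Why: Ring-closing olefin metathesis with tandem hydrogenation: the ruthenium alkylidene loads onto the terminal vinyl group (C5), engages the propenyl group (C6) through a ruthenacyclobutane and expels propene, which forms the C5=C6 bond; under hydrogen the same ruthenium charge becomes a hydride that saturates this bond, so C5 and C6 end as the two ring methylene groups. The closest known reaction type is the one-pot ring-closing metathesis/hydrogenation of 1,6-dienes to cyclopentanes. Ring C closes as a five-membered carbocycle by union of the two alkene termini, the only ring size this diene can reach. No stereocentre is created: the C7 centre is not acidic and is kept, and the two centres from step 3 are carried as a mixture because every diastereomer can cyclise. The step needs cyclisation to outrun oligomerisation, which the 1,6-spacing and high dilution secure, and it needs the ester and the allylic acetate to survive, which the neutral homogeneous hydrogenation secures.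

Step 5
Reactants: 8 ethyl (5S)-2-acetoxy-5-methylcyclopentane-1-carboxylate
Product: 9 ethyl (5S)-5-methylcyclopent-1-ene-1-carboxylate
Conditions: DBU (2 equiv), CH2Cl2, 25 °C
Reagents that add atoms: none
Why: E1cB elimination of acetic acid through the ester enolate gives the conjugated C7a=C4a ester from every diastereomer of 8, and the C7 centre, which is not acidic because it is cross-conjugated, keeps its configuration.

Step 6
Reactants: 9 ethyl (5S)-5-methylcyclopent-1-ene-1-carboxylate
Product: 10 [(5S)-5-methylcyclopent-1-en-1-yl]methanol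
Conditions: i-Bu2AlH (2.5 equiv), CH2Cl2, −78 to 0 °C; aqueous Rochelle salt
Reagents that add atoms: none
Why: 1,2-Reduction of the conjugated ester by the aluminium hydride gives the allylic alcohol and leaves the ring alkene alone.

Step 7
Reactants: 10 [(5S)-5-methylcyclopent-1-en-1-yl]methanol
Product: 11 (5S)-5-methylcyclopent-1-ene-1-carbaldehyde
Conditions: MnO2 (15 equiv), CH2Cl2, 25 °C
Reagents that add atoms: none
Why: Allylic alcohol oxidation on manganese dioxide stops at the enal, which is volatile and is carried on as a solution.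

Step 8
Reactants: 12 4-methylpent-1-yne
Product: 14 6-methylhept-3-yne, via lithium acetylide 13 (not isolated)
Conditions: n-BuLi (1.05 equiv), THF, −78 °C; then EtI (1.3 equiv), DMPU, −78 to 25 °C
Reagents that add atoms: iodoethane CCI
Why: Deprotonation of the terminal alkyne and SN2 alkylation of acetylide 13 by the primary iodide.

Step 9
Reactants: 14 6-methylhept-3-yne
Product: 15 6-methylheptane-3,4-dione
Conditions: RuCl3·xH2O (2 mol %), NaIO4 (2.2 equiv), EtOAc/MeCN/H2O, 0 °C
Reagents that add atoms: sodium periodate [Na+].[O-]I(=O)(=O)=O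
Why: Oxidation of the internal alkyne to the 1,2-diketone by ruthenium tetroxide RuO4, which is regenerated in the flask by periodate, the oxidation being stopped before C–C cleavage sets in.

Step 10
Reactants: 11 (5S)-5-methylcyclopent-1-ene-1-carbaldehyde; 15 6-methylheptane-3,4-dione
Product: 17 1-[(4aS,7S,7aR)-1-hydroxy-4,7-dimethyl-1,4a,5,6,7,7a-hexahydrocyclopenta[c]pyran-3-yl]-3-methylbutan-1-one (anomeric mixture), via keto aldehyde 16 (not isolated)
Conditions: pyrrolidine (20 mol %), PhCO2H (20 mol %), CH2Cl2, 0 to 25 °C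
Reagents that add atoms: none
Why: Domino Michael addition/hemiacetalisation under iminium activation: the enol of 15 adds through its less hindered ethyl-side α-carbon to C4a of the iminium ion on the face anti to the C7 methyl group, the enamine formed is protonated at C7a anti to the new side chain, and the diosphenol oxygen of cis aldehyde 16 closes the lactol, so C4a and C7a are set by substrate control while C4 is erased by enolisation and C1 stays an anomeric mixture.

Step 11
Reactants: 18 1-(2-hydroxy-6-methylphenyl)ethan-1-one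
Product: 20 4-hydroxy-5-methyl-2H-chromen-2-one, via keto ester 19 (not isolated)
Conditions: NaH (3.5 equiv), (EtO)2CO, toluene, 110 °C; then aqueous HCl
Reagents that add atoms: diethyl carbonate CCOC(=O)OCC
Why: Claisen C-acylation of the ketone enolate by diethyl carbonate gives keto ester 19, whose phenoxide closes the lactone to the 4-hydroxycoumarin.

Step 12
Reactants: 17 1-[(4aS,7S,7aR)-1-hydroxy-4,7-dimethyl-1,4a,5,6,7,7a-hexahydrocyclopenta[c]pyran-3-yl]-3-methylbutan-1-one; 20 4-hydroxy-5-methyl-2H-chromen-2-one
Product: 21 4-hydroxy-5-methyl-3-[(1R,4aS,7S,7aR)-4,7-dimethyl-3-(3-methylbutanoyl)-1,4a,5,6,7,7a-hexahydrocyclopenta[c]pyran-1-yl]-2H-chromen-2-one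
Conditions: BF3·OEt2 (0.3 equiv), 4 Å molecular sieves, CH2Cl2/MeCN, −30 to 0 °C
Reagents that add atoms: none
Why: Friedel–Crafts-type C-alkylation: the Lewis acid ionises the lactol to the cyclic oxocarbenium ion and the nucleophilic C3 of the 4-hydroxycoumarin attacks C1 on the convex face of the cis-fused bicycle, anti to the C7a–C7 bond, which sets the (1R) centre, while any O-linked acetal re-ionises and drains to the C–C bonded product.

Step 13
Reactants: 21 4-hydroxy-5-methyl-3-[(1R,4aS,7S,7aR)-4,7-dimethyl-3-(3-methylbutanoyl)-1,4a,5,6,7,7a-hexahydrocyclopenta[c]pyran-1-yl]-2H-chromen-2-one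
Product: 23 2-methoxy-5-methyl-3-[(1R,4aS,7S,7aR)-4,7-dimethyl-3-(3-methylbutanoyl)-1,4a,5,6,7,7a-hexahydrocyclopenta[c]pyran-1-yl]-4H-chromen-4-one, via pyrylium triflate 22 (not isolated)
Conditions: MeOTf (1.2 equiv), CH2Cl2, 0 to 25 °C; then saturated aqueous NaHCO3
Reagents that add atoms: methyl trifluoromethanesulfonate COS(=O)(=O)C(F)(F)F
Why: O-Methylation of a tautomeric ambident system by a hard methylating agent takes place at the basic lactone carbonyl oxygen, remote from the mobile proton, to give hydroxypyrylium salt 22, and deprotonation on work-up should leave the 2-methoxychromone and not the 4-methoxycoumarin, helped by the peri 5-methyl group that shields the 4-oxygen.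

**Compound list**

1 | (E)-pent-3-en-2-one | C/C=C/C(C)=O | starting material
2 | (2R,3E)-pent-3-en-2-ol | C/C=C/[C@@H](C)O | intermediate
3 | 1-ethoxy-1-[(2R,3E)-pent-3-en-2-yloxy]ethene (ketene acetal, not isolated) | C=C(OCC)O[C@H](C)/C=C/C | intermediate
4 | ethyl (3R,4E)-3-methylhex-4-enoate | CCOC(=O)C[C@@H](C)/C=C/C | intermediate
5 | lithium alkoxide of ethyl 3-hydroxy-2-[(2S,3E)-pent-3-en-2-yl]pent-4-enoate (aldolate, diastereomer mixture, not isolated) | CCOC(=O)C(C([O-])C=C)[C@@H](C)/C=C/C.[Li+] | intermediate
6 | ethyl 3-acetoxy-2-[(2S,3E)-pent-3-en-2-yl]pent-4-enoate (diastereomer mixture at C2 and C3) | CCOC(=O)C(C(OC(C)=O)C=C)[C@@H](C)/C=C/C | intermediate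
7 | ethyl (5S)-2-acetoxy-5-methylcyclopent-3-ene-1-carboxylate (diastereomer mixture at C1 and C2, not isolated) | CCOC(=O)C1C(OC(C)=O)C=C[C@@H]1C | intermediate
8 | ethyl (5S)-2-acetoxy-5-methylcyclopentane-1-carboxylate (diastereomer mixture at C1 and C2) | CCOC(=O)C1C(OC(C)=O)CC[C@@H]1C | intermediate
9 | ethyl (5S)-5-methylcyclopent-1-ene-1-carboxylate | CCOC(=O)C1=CCC[C@@H]1C | intermediate
10 | [(5S)-5-methylcyclopent-1-en-1-yl]methanol | OCC1=CCC[C@@H]1C | intermediate
11 | (5S)-5-methylcyclopent-1-ene-1-carbaldehyde | O=CC1=CCC[C@@H]1C | intermediate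
12 | 4-methylpent-1-yne | C#CCC(C)C | starting material
13 | lithium 4-methylpent-1-yn-1-ide (not isolated) | [Li+].[C-]#CCC(C)C | intermediate
14 | 6-methylhept-3-yne | CCC#CCC(C)C | intermediate
15 | 6-methylheptane-3,4-dione | CCC(=O)C(=O)CC(C)C | intermediate
16 | (1R,2S,5S)-5-methyl-2-(6-methyl-3,4-dioxoheptan-2-yl)cyclopentane-1-carbaldehyde (side-chain C2 epimers, not isolated) | O=C[C@@H]1[C@@H](C)CC[C@@H]1C(C)C(=O)C(=O)CC(C)C | intermediate
17 | 1-[(4aS,7S,7aR)-1-hydroxy-4,7-dimethyl-1,4a,5,6,7,7a-hexahydrocyclopenta[c]pyran-3-yl]-3-methylbutan-1-one (anomeric mixture at C1) | OC1OC(C(=O)CC(C)C)=C(C)[C@H]2CC[C@H](C)[C@H]21 | intermediate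
18 | 1-(2-hydroxy-6-methylphenyl)ethan-1-one | CC(=O)c1c(C)cccc1O | starting material
19 | ethyl 3-(2-hydroxy-6-methylphenyl)-3-oxopropanoate (present as its sodium salt, not isolated) | CCOC(=O)CC(=O)c1c(C)cccc1O | intermediate
20 | 4-hydroxy-5-methyl-2H-chromen-2-one | Cc1cccc2oc(=O)cc(O)c12 | intermediate
21 | 4-hydroxy-5-methyl-3-[(1R,4aS,7S,7aR)-4,7-dimethyl-3-(3-methylbutanoyl)-1,4a,5,6,7,7a-hexahydrocyclopenta[c]pyran-1-yl]-2H-chromen-2-one | O=c1oc2cccc(C)c2c(O)c1[C@@H]1OC(C(=O)CC(C)C)=C(C)[C@H]2CC[C@H](C)[C@H]21 | intermediate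
22 | 4-hydroxy-2-methoxy-5-methyl-3-[(1R,4aS,7S,7aR)-4,7-dimethyl-3-(3-methylbutanoyl)-1,4a,5,6,7,7a-hexahydrocyclopenta[c]pyran-1-yl]chromenylium trifluoromethanesulfonate (not isolated) | COc1[o+]c2cccc(C)c2c(O)c1[C@@H]1OC(C(=O)CC(C)C)=C(C)[C@H]2CC[C@H](C)[C@H]21.[O-]S(=O)(=O)C(F)(F)F | intermediate
23 | 2-methoxy-5-methyl-3-[(1R,4aS,7S,7aR)-4,7-dimethyl-3-(3-methylbutanoyl)-1,4a,5,6,7,7a-hexahydrocyclopenta[c]pyran-1-yl]-4H-chromen-4-one | COc1oc2cccc(C)c2c(=O)c1[C@@H]1OC(C(=O)CC(C)C)=C(C)[C@H]2CC[C@H](C)[C@H]21 | target

**Total step count:** 13. **Longest linear sequence:** 10 steps (steps 1–7, 10, 12 and 13).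

**Steps most likely to fail**

First, step 10. The diketone may enolise on its isobutyl side or condense with itself faster than it adds to the hindered iminium ion, and the ring-fusion centre C7a may epimerise if the enamine re-forms from the open aldehyde. The fallback sets out from enal 11 and builds the acyl group stepwise from a donor that can enolise on one side only. Amine/acid-catalysed Michael addition/hemiacetalisation with ethyl 2-oxobutanoate should give ethyl (4aS,7S,7aR)-1-hydroxy-4,7-dimethyl-1,4a,5,6,7,7a-hexahydrocyclopenta[c]pyran-3-carboxylate F1. MeOH with pyridinium p-toluenesulfonate should give ethyl (4aS,7S,7aR)-1-methoxy-4,7-dimethyl-1,4a,5,6,7,7a-hexahydrocyclopenta[c]pyran-3-carboxylate F2. MeNHOMe·HCl with i-PrMgCl should give (4aS,7S,7aR)-N,1-dimethoxy-N,4,7-trimethyl-1,4a,5,6,7,7a-hexahydrocyclopenta[c]pyran-3-carboxamide F3. i-BuMgBr should give 1-[(4aS,7S,7aR)-1-methoxy-4,7-dimethyl-1,4a,5,6,7,7a-hexahydrocyclopenta[c]pyran-3-yl]-3-methylbutan-1-one F4. F4 is ionised by BF3·OEt2 in the presence of coumarin 20 and comes back to the route at 21.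

Second, step 13. Methylation may go to the 4-oxygen, and the acidic pyrylium salt may ionise the C1–O bond and scramble C1. The fallback sets out from acetophenone 18 and lactol 17 and fixes the methoxy position before the C–C bond is made. CS2 with t-BuOK should give 4-hydroxy-5-methyl-2H-chromene-2-thione F5, and MeI with K2CO3 should give 5-methyl-2-(methylsulfanyl)-4H-chromen-4-one F6. mCPBA should give 2-(methanesulfonyl)-5-methyl-4H-chromen-4-one F7, and NaOMe in MeOH should give 2-methoxy-5-methyl-4H-chromen-4-one F8 by addition–elimination. BF3·OEt2-mediated alkylation of F8 at C3 by lactol 17 comes back to the route at target 23.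

Third, step 12. The oxocarbenium ion may lose the C7a proton and re-protonate (epimerisation of the ring fusion), or the nucleophile may attack the concave face. The fallback sets out from lactol 17 and coumarin 20 and joins them through oxygen first. A Mitsunobu reaction (PPh3, diisopropyl azodicarboxylate) should give 5-methyl-4-{[(4aS,7S,7aR)-4,7-dimethyl-3-(3-methylbutanoyl)-1,4a,5,6,7,7a-hexahydrocyclopenta[c]pyran-1-yl]oxy}-2H-chromen-2-one F9 without a free cation. Sc(OTf)3 at −78 °C should then trigger an O-to-C (Fries-type) shift inside the ion pair and come back to the route at 21.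

Further compounds
F1 | step 10 | ethyl (4aS,7S,7aR)-1-hydroxy-4,7-dimethyl-1,4a,5,6,7,7a-hexahydrocyclopenta[c]pyran-3-carboxylate | OC1OC(C(=O)OCC)=C(C)[C@H]2CC[C@H](C)[C@H]21
F2 | step 10 | ethyl (4aS,7S,7aR)-1-methoxy-4,7-dimethyl-1,4a,5,6,7,7a-hexahydrocyclopenta[c]pyran-3-carboxylate | COC1OC(C(=O)OCC)=C(C)[C@H]2CC[C@H](C)[C@H]21
F3 | step 10 | (4aS,7S,7aR)-N,1-dimethoxy-N,4,7-trimethyl-1,4a,5,6,7,7a-hexahydrocyclopenta[c]pyran-3-carboxamide | COC1OC(C(=O)N(C)OC)=C(C)[C@H]2CC[C@H](C)[C@H]21
F4 | step 10 | 1-[(4aS,7S,7aR)-1-methoxy-4,7-dimethyl-1,4a,5,6,7,7a-hexahydrocyclopenta[c]pyran-3-yl]-3-methylbutan-1-one | COC1OC(C(=O)CC(C)C)=C(C)[C@H]2CC[C@H](C)[C@H]21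
F5 | step 13 | 4-hydroxy-5-methyl-2H-chromene-2-thione | Cc1cccc2oc(=S)cc(O)c12
F6 | step 13 | 5-methyl-2-(methylsulfanyl)-4H-chromen-4-one | CSc1cc(=O)c2c(C)cccc2o1
F7 | step 13 | 2-(methanesulfonyl)-5-methyl-4H-chromen-4-one | CS(=O)(=O)c1cc(=O)c2c(C)cccc2o1
F8 | step 13 | 2-methoxy-5-methyl-4H-chromen-4-one | COc1cc(=O)c2c(C)cccc2o1
F9 | step 12 | 5-methyl-4-{[(4aS,7S,7aR)-4,7-dimethyl-3-(3-methylbutanoyl)-1,4a,5,6,7,7a-hexahydrocyclopenta[c]pyran-1-yl]oxy}-2H-chromen-2-one | Cc1cccc2oc(=O)cc(OC3OC(C(=O)CC(C)C)=C(C)[C@H]4CC[C@H](C)[C@H]43)c12
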